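A direct plan would make the C7–aryl bond last: an arylmetal reagent from iodide A1 would be added under Felkin–Anh control to the α-aryloxy aldehyde A2, which would come from O-benzylserine through the α-triflyloxy ester A3, its displacement by the phenoxide of dihydrosinapyl alcohol, and semi-reduction. Its weakest steps would be:
- the SN2 displacement on A3 by the hindered 2,6-dimethoxyphenoxide, where elimination and loss of optical purity would compete;
- the semi-reduction to A2 and its handling, since C8–H next to a formyl and an aryloxy group would epimerise easily;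
- the aryl addition itself, which would set C7 only by 1,2-induction from that labile centre.

The route rests on cutting the C7–C8 bond so that C7 comes from the non-enolisable ring A aldehyde 3 and the O–C8–C9 unit from an (E)-γ-aryloxyallylboronate 8, in which the hindered ring B ether oxygen is already attached to the future C8 (made by propargylation of the phenol at a primary carbon). One chiral phosphoric acid-catalysed allylboration forms C7–C8 and sets both stereocentres together through a chair transition state: the E geometry gives the anti (erythro) pair, the catalyst the absolute sense. No substitution by the 2,6-dimethoxyphenoxide at a stereogenic carbon, no epimerisable aldehyde partner and no 1,2-induction are needed; the vinyl group left behind is cut down to C9H2OH.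

Key step: step 5

Remark: neolignan numbering is used (C7 = benzylic carbinol carbon on ring A, C8 = carbon bearing the ring B ether oxygen, C9 = hydroxymethyl carbon; ring A = guaiacyl ring, ring B = 2,6-dimethoxyphenyl ring); the target is (7S,8R), erythro.

Step 1
Reactants: 1 vanillin; 2 1,3-bis(benzyloxy)propan-2-ol
Product: 3 4-{[1,3-bis(benzyloxy)propan-2-yl]oxy}-3-methoxybenzaldehyde
Conditions: PPh3 (1.3 equiv), DIAD (1.3 equiv), THF, 0 °C → rt, 16 h
Reagents that add atoms: none
Why: Mitsunobu etherification, in which the phenol of vanillin (acidified by the para-formyl group) is alkylated by the activated secondary alcohol, whose carbinol carbon carries two identical CH2OBn arms, so that no stereocentre arises and the aldehyde is untouched.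

Step 2
Reactants: 4 4-(3-hydroxypropyl)-2,6-dimethoxyphenol (dihydrosinapyl alcohol)
Product: 5 3-[3,5-dimethoxy-4-(prop-2-yn-1-yloxy)phenyl]propan-1-ol
Conditions: propargyl bromide (1.2 equiv), K2CO3 (2 equiv), acetone, reflux, 6 h
Reagents that add atoms: propargyl bromide, BrCC#C
Why: Williamson ether synthesis, in which K2CO3 ionises only the phenol and the hindered 2,6-dimethoxyphenoxide is alkylated at an unhindered primary propargylic carbon, which fixes the ring B oxygen on the future C8 before that carbon is stereogenic.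

Step 3
Reactants: 5 3-[3,5-dimethoxy-4-(prop-2-yn-1-yloxy)phenyl]propan-1-ol
Product: 6 5-[3-(benzyloxy)propyl]-1,3-dimethoxy-2-(prop-2-yn-1-yloxy)benzene
Conditions: NaH (1.2 equiv), BnBr (1.2 equiv), Bu4NI (5 mol %), THF, 0 °C → rt
Reagents that add atoms: benzyl bromide, BrCc1ccccc1
Why: Williamson benzylation of the primary sodium alkoxide under iodide catalysis, which at 0 °C to rt should be faster than deprotonation of the terminal alkyne or isomerisation of the propargyl ether.

Step 4
Reactants: 6 5-[3-(benzyloxy)propyl]-1,3-dimethoxy-2-(prop-2-yn-1-yloxy)benzene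
Product: 7 2-[(E)-3-{4-[3-(benzyloxy)propyl]-2,6-dimethoxyphenoxy}prop-1-en-1-yl]-4,4,5,5-tetramethyl-1,3,2-dioxaborolane
Conditions: pinacolborane (1.3 equiv), Cp2Zr(H)Cl (5 mol %), Et3N (10 mol %), neat, 60 °C, 16 h
Reagents that add atoms: pinacolborane, CC1(C)OBOC1(C)C
Why: Zirconocene hydride-catalysed hydroboration of a terminal alkyne with pinacolborane, a syn addition with boron at the terminal carbon that should give the (E)-1-alkenylboronate while both ethers stay inert.

Step 5
Reactants: 7 2-[(E)-3-{4-[3-(benzyloxy)propyl]-2,6-dimethoxyphenoxy}prop-1-en-1-yl]-4,4,5,5-tetramethyl-1,3,2-dioxaborolane; 3 4-{[1,3-bis(benzyloxy)propan-2-yl]oxy}-3-methoxybenzaldehyde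
Product: 10 (1S,2R)-1-(4-{[1,3-bis(benzyloxy)propan-2-yl]oxy}-3-methoxyphenyl)-2-{4-[3-(benzyloxy)propyl]-2,6-dimethoxyphenoxy}but-3-en-1-ol, via allylboronate 8 (not isolated), via borate ester 9 (not isolated)
Conditions: 7 (1.3 equiv), [Ir(cod)(PPh2Me)2]PF6 (3 mol %, activated with H2, then Ar), THF, rt, 2 h; filtration through Florisil under Ar, solvent changed to toluene; 3 (1.0 equiv), (R)-TRIP [(R)-3,3′-bis(2,4,6-triisopropylphenyl)-1,1′-binaphthyl-2,2′-diyl hydrogen phosphate] (5 mol %), 4 Å MS, −30 °C, 24–48 h; aq. NaHCO3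
Reagents that add atoms: none
Why: The cationic iridium hydride formed from [Ir(cod)(PPh2Me)2]PF6 and H2 should move the double bond of 7 by insertion and β-hydride elimination into conjugation with the aryloxy oxygen to give the (E)-enol ether 8, as is known for 3-siloxy-1-alkenylboronates, and after removal of iridium 8 should add to 3 in an allylboration through a closed six-membered chair transition state, borate 9 being hydrolysed on work-up. The closest known reaction type is the chiral phosphoric acid-catalysed allylboration of aryl aldehydes with (E)-γ-substituted allyl pinacolboronates made by iridium-catalysed isomerisation of 1-alkenylboronates, which gives anti homoallylic alcohols. No ring is closed. C8 is controlled by the alkene geometry: with the aryl group of the aldehyde and the γ-aryloxy group of the E reagent both equatorial in the chair, C7–OH and C8–OAr should come out anti, that is erythro. C7 is controlled by the catalyst: (R)-TRIP, hydrogen-bonded through P–OH to the pseudo-axial boronate oxygen and through P=O to the formyl hydrogen, should direct the allyl group to the Re face of the aldehyde as it does for benzaldehyde, which here means (7S) and, with the anti relation, (8R). The step needs a clean E geometry, γ-attack and suppression of the uncatalysed pathway, which the E-selective isomerisation, the cyclic transition state and the low temperature should secure, while the non-enolisable aldehyde 3 has no other reaction channel.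

Step 6
Reactants: 10 (1S,2R)-1-(4-{[1,3-bis(benzyloxy)propan-2-yl]oxy}-3-methoxyphenyl)-2-{4-[3-(benzyloxy)propyl]-2,6-dimethoxyphenoxy}but-3-en-1-ol
Product: 13 (1S,2R)-1-(4-{[1,3-bis(benzyloxy)propan-2-yl]oxy}-3-methoxyphenyl)-2-{4-[3-(benzyloxy)propyl]-2,6-dimethoxyphenoxy}propane-1,3-diol, via triol 11 (not isolated), via aldehyde 12 (not isolated)
Conditions: OsO4 (2 mol %), NaIO4 (4 equiv), 2,6-lutidine (2 equiv), 1,4-dioxane–H2O 3:1, rt; extractive work-up; NaBH4 (2 equiv), EtOH, 0 °C
Reagents that add atoms: osmium tetroxide, O=[Os](=O)(=O)=O (its oxygen ends at C9; it is regenerated by sodium periodate, [Na+].[O-]I(=O)(=O)=O)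
Why: Lemieux–Johnson cleavage followed by borohydride reduction, in which OsO4 should dihydroxylate only the terminal alkene to triol 11, periodate cleaves its 1,2-diol but not the 1,3-related C7–OH, and the buffered conditions with immediate reduction of aldehyde 12 at 0 °C should keep C8 intact, no new stereocentre being formed.

Step 7
Reactants: 13 (1S,2R)-1-(4-{[1,3-bis(benzyloxy)propan-2-yl]oxy}-3-methoxyphenyl)-2-{4-[3-(benzyloxy)propyl]-2,6-dimethoxyphenoxy}propane-1,3-diol
Product: 14 (1S,2R)-1-{4-[(1,3-dihydroxypropan-2-yl)oxy]-3-methoxyphenyl}-2-[4-(3-hydroxypropyl)-2,6-dimethoxyphenoxy]propane-1,3-diol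
Conditions: H2 (1 atm), Pd/C (10 wt % Pd), EtOAc–EtOH 1:1, rt
Reagents that add atoms: none
Why: Catalytic hydrogenolysis of three primary benzyl ethers under neutral conditions, in which the alkyl aryl ethers and the secondary benzylic alcohol should persist and no stereocentre is touched.

## Compound list

1 | vanillin (4-hydroxy-3-methoxybenzaldehyde) | COc1cc(C=O)ccc1O | starting material
2 | 1,3-bis(benzyloxy)propan-2-ol | OC(COCc1ccccc1)COCc1ccccc1 | starting material
3 | 4-{[1,3-bis(benzyloxy)propan-2-yl]oxy}-3-methoxybenzaldehyde | COc1cc(C=O)ccc1OC(COCc1ccccc1)COCc1ccccc1 | intermediate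
4 | 4-(3-hydroxypropyl)-2,6-dimethoxyphenol (dihydrosinapyl alcohol) | COc1cc(CCCO)cc(OC)c1O | starting material
5 | 3-[3,5-dimethoxy-4-(prop-2-yn-1-yloxy)phenyl]propan-1-ol | COc1cc(CCCO)cc(OC)c1OCC#C | intermediate
6 | 5-[3-(benzyloxy)propyl]-1,3-dimethoxy-2-(prop-2-yn-1-yloxy)benzene | COc1cc(CCCOCc2ccccc2)cc(OC)c1OCC#C | intermediate
7 | 2-[(E)-3-{4-[3-(benzyloxy)propyl]-2,6-dimethoxyphenoxy}prop-1-en-1-yl]-4,4,5,5-tetramethyl-1,3,2-dioxaborolane | COc1cc(CCCOCc2ccccc2)cc(OC)c1OC/C=C/B1OC(C)(C)C(C)(C)O1 | intermediate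
8 | 2-[(E)-3-{4-[3-(benzyloxy)propyl]-2,6-dimethoxyphenoxy}prop-2-en-1-yl]-4,4,5,5-tetramethyl-1,3,2-dioxaborolane ((E)-γ-aryloxyallylboronate, formed in the flask) | COc1cc(CCCOCc2ccccc2)cc(OC)c1O/C=C/CB1OC(C)(C)C(C)(C)O1 | intermediate
9 | 2-{[(1S,2R)-1-(4-{[1,3-bis(benzyloxy)propan-2-yl]oxy}-3-methoxyphenyl)-2-{4-[3-(benzyloxy)propyl]-2,6-dimethoxyphenoxy}but-3-en-1-yl]oxy}-4,4,5,5-tetramethyl-1,3,2-dioxaborolane (borate ester, formed in the flask) | COc1cc([C@H](OB4OC(C)(C)C(C)(C)O4)[C@@H](C=C)Oc2c(OC)cc(CCCOCc3ccccc3)cc2OC)ccc1OC(COCc1ccccc1)COCc1ccccc1 | intermediate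
10 | (1S,2R)-1-(4-{[1,3-bis(benzyloxy)propan-2-yl]oxy}-3-methoxyphenyl)-2-{4-[3-(benzyloxy)propyl]-2,6-dimethoxyphenoxy}but-3-en-1-ol | COc1cc([C@H](O)[C@@H](C=C)Oc2c(OC)cc(CCCOCc3ccccc3)cc2OC)ccc1OC(COCc1ccccc1)COCc1ccccc1 | intermediate
11 | (2RS,3S,4S)-4-(4-{[1,3-bis(benzyloxy)propan-2-yl]oxy}-3-methoxyphenyl)-3-{4-[3-(benzyloxy)propyl]-2,6-dimethoxyphenoxy}butane-1,2,4-triol (C7 and C8 as in 10, both epimers at the new carbinol carbon; formed in the flask) | COc1cc([C@H](O)[C@@H](C(O)CO)Oc2c(OC)cc(CCCOCc3ccccc3)cc2OC)ccc1OC(COCc1ccccc1)COCc1ccccc1 | intermediate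
12 | (2S,3S)-3-(4-{[1,3-bis(benzyloxy)propan-2-yl]oxy}-3-methoxyphenyl)-2-{4-[3-(benzyloxy)propyl]-2,6-dimethoxyphenoxy}-3-hydroxypropanal (formed in the flask) | COc1cc([C@H](O)[C@@H](C=O)Oc2c(OC)cc(CCCOCc3ccccc3)cc2OC)ccc1OC(COCc1ccccc1)COCc1ccccc1 | intermediate
13 | (1S,2R)-1-(4-{[1,3-bis(benzyloxy)propan-2-yl]oxy}-3-methoxyphenyl)-2-{4-[3-(benzyloxy)propyl]-2,6-dimethoxyphenoxy}propane-1,3-diol | COc1cc([C@H](O)[C@@H](CO)Oc2c(OC)cc(CCCOCc3ccccc3)cc2OC)ccc1OC(COCc1ccccc1)COCc1ccccc1 | intermediate
14 | (1S,2R)-1-{4-[(1,3-dihydroxypropan-2-yl)oxy]-3-methoxyphenyl}-2-[4-(3-hydroxypropyl)-2,6-dimethoxyphenoxy]propane-1,3-diol (7S,8R in neolignan numbering) | COc1cc([C@H](O)[C@@H](CO)Oc2c(OC)cc(CCCO)cc2OC)ccc1OC(CO)CO | target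

Total step count: 7. Longest linear sequence: 6 steps (4 → 5 → 6 → 7 → 10 → 13 → 14); step 1 supplies the second branch.

Steps most likely to fail:

Step 5 (key step). The step could fail through an E/Z mixture of 8 (which would erode the anti relation), through acid-induced loss of the enol ether, or through poor facial selectivity of the catalyst with this bulky γ-aryloxy reagent. Stereocontrol would then be moved from the catalyst to a resolution. The fallback sets out from 7 and 3 and comes back at 10. Allylboronate 8, made as in step 5, would be combined with 3 without phosphoric acid (toluene, 40 °C). The same chair transition state should give the racemic anti borate ester F1 and, after aqueous work-up, the racemic anti alcohol rac-(1S,2R)-1-(4-{[1,3-bis(benzyloxy)propan-2-yl]oxy}-3-methoxyphenyl)-2-{4-[3-(benzyloxy)propyl]-2,6-dimethoxyphenoxy}but-3-en-1-ol F2, any syn isomer being removed by chromatography. An acylative kinetic resolution would follow, with the enantiomer of benzotetramisole that acylates the (1R,2S) antipode (expected to be the S catalyst, by analogy with 1-arylalkanols; 5 mol %), isobutyric anhydride (0.6 equiv) and i-Pr2NEt in CHCl3 at 0 °C. It should convert the unwanted enantiomer into the (1R,2S)-isobutyrate F3 and leave the (1S,2R)-alcohol 10.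

Step 6. The β-hydroxy-α-aryloxy aldehyde 12 could epimerise at C8, fragment by retro-aldol reaction or lose water before it is reduced. The hydroxyl at C7 would then be blocked first. The fallback sets out from 10 and comes back at 13. Silylation (TBSOTf, 2,6-lutidine, CH2Cl2, −78 °C) would give the silyl ether F4. Cleavage under the conditions of step 6 would give, via the diol F5, the β-silyloxy aldehyde F6, which cannot undergo retro-aldol cleavage. NaBH4 would give the alcohol F7, and Bu4NF in THF would remove the silyl group and return 13.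

Step 7. Hydrogenolysis could also remove the benzylic hydroxyl at C7, or stall at the aliphatic benzyl ethers. The benzyl groups would then be removed by electron transfer in solution instead of on a metal surface. The fallback sets out from 13 and comes back at 14, with no new intermediate. The two hydroxyls of 13 would be deprotonated (n-BuLi, 2 equiv, THF, −78 °C) and the dilithium alkoxide treated with lithium 4,4′-di-tert-butylbiphenylide (about 7 equiv, THF, −78 °C; NH4Cl quench). The benzyl ethers should fragment to toluene and alkoxides, while the benzylic C7–O bond is held as an alkoxide that cannot leave. Alkyl aryl ethers react much more slowly at this temperature.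

Further compounds

F1 | step 5 | rac-2-{[(1S,2R)-1-(4-{[1,3-bis(benzyloxy)propan-2-yl]oxy}-3-methoxyphenyl)-2-{4-[3-(benzyloxy)propyl]-2,6-dimethoxyphenoxy}but-3-en-1-yl]oxy}-4,4,5,5-tetramethyl-1,3,2-dioxaborolane (racemic anti borate ester, both enantiomers) | COc1cc([C@H](OB4OC(C)(C)C(C)(C)O4)[C@@H](C=C)Oc2c(OC)cc(CCCOCc3ccccc3)cc2OC)ccc1OC(COCc1ccccc1)COCc1ccccc1.COc1cc([C@@H](OB4OC(C)(C)C(C)(C)O4)[C@H](C=C)Oc2c(OC)cc(CCCOCc3ccccc3)cc2OC)ccc1OC(COCc1ccccc1)COCc1ccccc1
F2 | step 5 | rac-(1S,2R)-1-(4-{[1,3-bis(benzyloxy)propan-2-yl]oxy}-3-methoxyphenyl)-2-{4-[3-(benzyloxy)propyl]-2,6-dimethoxyphenoxy}but-3-en-1-ol (racemic anti alcohol, both enantiomers) | COc1cc([C@H](O)[C@@H](C=C)Oc2c(OC)cc(CCCOCc3ccccc3)cc2OC)ccc1OC(COCc1ccccc1)COCc1ccccc1.COc1cc([C@@H](O)[C@H](C=C)Oc2c(OC)cc(CCCOCc3ccccc3)cc2OC)ccc1OC(COCc1ccccc1)COCc1ccccc1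
F3 | step 5 | (1R,2S)-1-(4-{[1,3-bis(benzyloxy)propan-2-yl]oxy}-3-methoxyphenyl)-2-{4-[3-(benzyloxy)propyl]-2,6-dimethoxyphenoxy}but-3-en-1-yl 2-methylpropanoate | COc1cc([C@@H](OC(=O)C(C)C)[C@H](C=C)Oc2c(OC)cc(CCCOCc3ccccc3)cc2OC)ccc1OC(COCc1ccccc1)COCc1ccccc1
F4 | step 6 | tert-butyl{[(1S,2R)-1-(4-{[1,3-bis(benzyloxy)propan-2-yl]oxy}-3-methoxyphenyl)-2-{4-[3-(benzyloxy)propyl]-2,6-dimethoxyphenoxy}but-3-en-1-yl]oxy}dimethylsilane | COc1cc([C@H](O[Si](C)(C)C(C)(C)C)[C@@H](C=C)Oc2c(OC)cc(CCCOCc3ccccc3)cc2OC)ccc1OC(COCc1ccccc1)COCc1ccccc1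
F5 | step 6 | (2RS,3R,4S)-4-(4-{[1,3-bis(benzyloxy)propan-2-yl]oxy}-3-methoxyphenyl)-3-{4-[3-(benzyloxy)propyl]-2,6-dimethoxyphenoxy}-4-[(tert-butyldimethylsilyl)oxy]butane-1,2-diol (both epimers at the new carbinol carbon) | COc1cc([C@H](O[Si](C)(C)C(C)(C)C)[C@@H](C(O)CO)Oc2c(OC)cc(CCCOCc3ccccc3)cc2OC)ccc1OC(COCc1ccccc1)COCc1ccccc1
F6 | step 6 | (2S,3S)-3-(4-{[1,3-bis(benzyloxy)propan-2-yl]oxy}-3-methoxyphenyl)-2-{4-[3-(benzyloxy)propyl]-2,6-dimethoxyphenoxy}-3-[(tert-butyldimethylsilyl)oxy]propanal | COc1cc([C@H](O[Si](C)(C)C(C)(C)C)[C@@H](C=O)Oc2c(OC)cc(CCCOCc3ccccc3)cc2OC)ccc1OC(COCc1ccccc1)COCc1ccccc1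
F7 | step 6 | (2R,3S)-3-(4-{[1,3-bis(benzyloxy)propan-2-yl]oxy}-3-methoxyphenyl)-2-{4-[3-(benzyloxy)propyl]-2,6-dimethoxyphenoxy}-3-[(tert-butyldimethylsilyl)oxy]propan-1-ol | COc1cc([C@H](O[Si](C)(C)C(C)(C)C)[C@@H](CO)Oc2c(OC)cc(CCCOCc3ccccc3)cc2OC)ccc1OC(COCc1ccccc1)COCc1ccccc1
F0 | step 7 | none | none
A1 | direct plan | 1-{[1,3-bis(benzyloxy)propan-2-yl]oxy}-4-iodo-2-methoxybenzene | COc1cc(I)ccc1OC(COCc1ccccc1)COCc1ccccc1
A2 | direct plan | (R)-3-(benzyloxy)-2-[4-(3-hydroxypropyl)-2,6-dimethoxyphenoxy]propanal | COc1cc(CCCO)cc(OC)c1O[C@H](COCc1ccccc1)C=O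
A3 | direct plan | methyl (S)-3-(benzyloxy)-2-{[(trifluoromethyl)sulfonyl]oxy}propanoate | FC(F)(F)S(=O)(=O)O[C@@H](COCc1ccccc1)C(=O)OC
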